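# Synthesis plan for Bisoflavolin K (22)

## The problem

Bisoflavolin K (22) is an achiral dimer of two different isoflavones. One half is a 7‑hydroxyisoflavone whose ring B carries a 4'‑hydroxyl and, at C3', a diaryl ether oxygen. The other half is an 8‑chloro‑7‑hydroxyisoflavone whose ring B is bound to that oxygen through C4'. With no stereocentre, the task is connectivity and regiochemistry: the 1,2,4‑pattern of the oxygenated ring B, a chlorine placed between O1 and the 7‑hydroxyl, and two 3‑aryl‑4‑pyranone rings that each keep a C2–H. The halves differ in the chlorine and in the point of attachment of the ether, so they must be built one after the other. Three free phenols, one of them ortho to the diaryl ether, have to be released without a late hydrogenolysis (aryl chloride) and without hot hydroxide, which opens chromones at C2. The deciding feature is ring A of the chlorine‑free half: it is fused to the pyranone at C4a–C8a, has hydrogen on C5, C6 and C8, and a single oxygen on C7. This is the pattern of a phenol formed from a ketene carbon (future C7) joined through one CH (C8) to C8a, and a vinyl group (C5, C6) on C4a. Ring A can therefore be grown last onto a finished 3‑aryl‑4‑pyranone by forming only the C6–C7 bond.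

## Retrosynthesis

**Chlorinated chromone last.** In 22 the acyl–arene bond C4–C4a and the one‑carbon bridge O1–C2/C2–C3 of the chlorinated isoflavone are cut. This leads through deoxybenzoin 21 to arylacetic acid 19 and 2‑chlororesorcinol 20. The cut is preferred to one at the diaryl ether or at C3–C1' because 20 already holds chlorine between two oxygens. Acylation can only go para to one hydroxyl and ortho to the other, and only the hydroxyl flanked by chlorine and ketone can close the ring, so chlorine ends on C8 without a halogenation step. The forward reaction must tolerate free phenols; arylacetic acids with free hydroxyls are standard partners in the BF3‑mediated acylation and one‑carbon closure.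

**Protecting groups.** Acid 19 is traced to 18, in which the 4'‑hydroxyl is a methyl ether and the acid a tert‑butyl ester. Both fall to BBr3 in one operation. The 7‑hydroxyl needs no protection because it is only created in the key step. The side chain is carried at the acid oxidation level from the start, which avoids a late alcohol oxidation. The tert‑butyl ester is chosen because it survives a saponification elsewhere (step 9).

**Key disconnection.** In 18 the C6–C7 bond is cut. The precursor is diazoketone 15, a monocyclic 4‑pyranone with the 3‑aryl group already in place. Ring‑A carbons C5/C6 are a vinyl group on pyranone C3 and C7/C8 are the diazoacetyl group on C2. Light converts 15 into dienylketene 16, which closes to dienone 17 and enolises to 18. The precursor is simpler by one ring. The forward reaction asks that 1,2‑shift beats carbene addition to the vinyl group and that the ketene meets no nucleophile.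

**Diazoketone.** Diazoketone 15 comes from acid 13 through chloride 14 and diazomethane, and 13 from methyl ester 12. The only demand is orthogonality to the tert‑butyl ester.

**Vinyl group.** The vinyl–C3 bond of 12 is cut to enol triflate 11, the sulfonate of 3‑hydroxypyranone 10, which is unmasked from benzyl ether 9. The neighbouring option, halogenating C3 of a 5‑arylpyranone late, is rejected. That position lies between ester and carbonyl on the electron‑poor double bond, and it would compete with two electron‑rich arene rings. An oxygen that sits on C3 from the outset removes the problem.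

**Aryl–pyranone bond.** Compound 9 is cut at C5–aryl (the future C3–C1' bond) into bromopyranone 8 and boronate 4. The polarity is that of the 3‑halochromone route to isoflavones, and the cut divides the molecule into two halves of similar size.

**Pyranone half.** Bromide 8 comes from ester 6 by bromination at C5, the only nucleophilic CH of the ring, through dibromide 7. Ester 6 comes from acid 5, a bulk intermediate that carries carboxyl on C2 and oxygen on C3. These are exactly the adjacent positions that become C8a and C4a.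

**Aryl half.** Boronate 4 comes from bromide 3 by borylation. The diaryl ether of 3 is cut into phenol 1 and boronic acid 2. A room‑temperature Chan–Lam coupling leaves the aryl bromide for the next step, and the substitution pattern of ring B is bought with 2.

## Roads not taken

**Alternative 1:** The cut is the pair of bonds C4a–C5 and C8–C8a of the chlorinated chromone. A Diels–Alder reaction between sulfinylpyranone A2 (racemic at sulfur), which already carries the complete chlorine‑free isoflavone as its dimethyl ether, and chloro diene A3 would give A1 after loss of the sulfinyl and methoxy groups. Two O‑demethylations would remain.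
- Merits: ring A of the chlorinated half arrives with chlorine and hydroxyl in place in one operation; it is the most convergent C–C bond formation of the four plans; it needs no diazo compound and no light.
- Weak points:
  - The C5=C6 bond of a 4‑pyranone is part of a vinylogous ester and a reluctant dienophile. Sulfinyl activation is proven on benzo‑fused pyranones, much less on a monocyclic one whose second enone double bond is also open to attack.
  - A3 has chlorine on its nucleophilic terminus and only one donor oxygen reinforcing that terminus, so it is less reactive and harder to prepare than doubly oxygen‑activated dienes without halogen.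
  - A2 needs a 3‑aryl‑4‑pyranone sulfenylated selectively at C5. This is the same pyranone functionalisation problem the chosen plan solves early on a small molecule, now placed at the end.
- Comparison: both plans annulate a benzene ring onto a pyranone. Alternative 1 does it intermolecularly and must win reactivity and regiochemistry. The chosen plan closes the ring intramolecularly with regiochemistry fixed by two substituents. Alternative 1 would be the better way to a chlorinated ring that could not be bought, but here that ring comes from 20 by an unambiguous acylation.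

**Alternative 2:** The cut is C3–C4 of the chlorine‑free pyranone. A carbene‑catalysed intramolecular aldehyde–ketone benzoin reaction of A5 would give 3‑hydroxychromanone A4 (racemic). Dehydration across C2–C3 and three O‑demethylations would follow.
- Merits: this closure is well established for 3‑hydroxychroman‑4‑ones, catalytic and run near room temperature, and A5 comes from a simple phenol O‑alkylation. As a ring closure it is probably more reliable than a photochemical cascade, and the step count is equal or lower.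
- Weak points:
  - A4 has a tertiary alcohol and a stereocentre that exist only to be destroyed. The elimination toward C2 competes with retro‑benzoin cleavage.
  - A5 already contains the finished chlorinated chromone, whose C2=C3 bond is an acceptor for the acyl anion equivalent and for the base.
  - Three methyl ethers, one next to chlorine, must be cleaved at the end.
- Comparison: the chosen plan sets against the better precedent that it reaches the aromatic oxidation level directly with the 7‑hydroxyl free, forms no stereocentre, and never exposes a completed chromone to a nucleophilic catalyst.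

**Alternative 3:** The cut is C2=C3 of the chlorine‑free pyranone. On heating, keto‑stabilised ylide A7 would attack its neighbouring aryl formate and give A6.
- Merits: the closure is neutral and thermal. A6 differs from 18 only by a methyl group on the 7‑oxygen and would enter the same endgame. Its precursors come from simple arenes, so this road is shorter than the chosen one.
- Weak points:
  - Aryl formates are among the most labile esters and pass their formyl group to any nucleophile, including the base that makes the ylide and a second ylide molecule.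
  - The ylide carbon is fully substituted and stabilised, so it is sluggish toward an ester carbonyl.
  - The 7‑O‑methyl ether must be cleaved later.
- Comparison: the chosen plan is longer. It sets against that a 7‑hydroxyl that appears unprotected, a C3–aryl bond made by cross‑coupling on a simple bromopyranone, and a closure that releases only nitrogen and does not depend on a formate surviving ylide formation.

Key step: step 11

## Route

Remark: 22 has no stereogenic element; the only stereocentres in the route are the two transient ones of dibromide 7, which are lost on elimination. Atom numbers C2–C6 refer to the 4‑pyranone ring of the intermediates. Ar = 3‑[4‑(2‑tert‑butoxy‑2‑oxoethyl)phenoxy]‑4‑methoxyphenyl; dppf = 1,1'‑bis(diphenylphosphino)ferrocene.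

Step 1
Reactants: 1 tert‑butyl 2‑(4‑hydroxyphenyl)acetate; 2 (5‑bromo‑2‑methoxyphenyl)boronic acid
Product: 3 tert‑butyl 2‑[4‑(5‑bromo‑2‑methoxyphenoxy)phenyl]acetate
Conditions: Cu(OAc)2 (1.0 equiv), pyridine (5 equiv), 4 Å MS, CH2Cl2, air (O2 as terminal oxidant), rt
Reagents that add atoms: none
Why: Chan–Lam O‑arylation; phenoxide and aryl group meet on copper and reductive elimination forms the C–O bond at room temperature. The aryl bromide and the ester with its benzylic CH2 are left alone, which a hot Ullmann coupling would not guarantee.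

Step 2
Reactants: 3 tert‑butyl 2‑[4‑(5‑bromo‑2‑methoxyphenoxy)phenyl]acetate
Product: 4 tert‑butyl 2‑{4‑[2‑methoxy‑5‑(4,4,5,5‑tetramethyl‑1,3,2‑dioxaborolan‑2‑yl)phenoxy]phenyl}acetate
Conditions: B2pin2 (1.2 equiv), Pd(dppf)Cl2 (3 mol%), KOAc (3 equiv), 1,4‑dioxane, 90 °C
Reagents that add atoms: bis(pinacolato)diboron, CC1(C)OB(OC1(C)C)B1OC(C)(C)C(C)(C)O1
Why: Miyaura borylation of an electron‑rich aryl bromide; KOAc is too weak a base to drive coupling of the new boronate with unreacted bromide or to enolise the ester.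

Step 3
Reactants: 5 3‑(benzyloxy)‑4‑oxo‑4H‑pyran‑2‑carboxylic acid
Product: 6 methyl 3‑(benzyloxy)‑4‑oxo‑4H‑pyran‑2‑carboxylate
Conditions: MeI (1.5 equiv), K2CO3 (1.5 equiv), DMF, rt
Reagents that add atoms: iodomethane, CI
Why: SN2 O‑alkylation of the carboxylate; the methyl ester masks the acid through the next five steps and can later be cleaved beside a tert‑butyl ester.

Step 4
Reactants: 6 methyl 3‑(benzyloxy)‑4‑oxo‑4H‑pyran‑2‑carboxylate
Product: 8 methyl 3‑(benzyloxy)‑5‑bromo‑4‑oxo‑4H‑pyran‑2‑carboxylate, via trans‑5,6‑dibromide 7 (not isolated)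
Conditions: Br2 (1.1 equiv), CH2Cl2, 0 °C → rt, dark; then Et3N (1.5 equiv), 0 °C
Reagents that add atoms: bromine, BrBr
Why: α‑Bromination of a vinylogous ester by addition–elimination, as in chromone → 3‑bromochromone. C5 is the only nucleophilic CH of the ring (α‑carbon of O1–C6=C5–C4=O), bromine adds across C5=C6, and the amine removes H5 with loss of the C6 bromide to restore the pyranone.

Step 5
Reactants: 4 tert‑butyl 2‑{4‑[2‑methoxy‑5‑(4,4,5,5‑tetramethyl‑1,3,2‑dioxaborolan‑2‑yl)phenoxy]phenyl}acetate; 8 methyl 3‑(benzyloxy)‑5‑bromo‑4‑oxo‑4H‑pyran‑2‑carboxylate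
Product: 9 methyl 5‑Ar‑3‑(benzyloxy)‑4‑oxo‑4H‑pyran‑2‑carboxylate
Conditions: Pd(dppf)Cl2 (5 mol%), CsF (3 equiv), 1,4‑dioxane, 80 °C
Reagents that add atoms: none
Why: Suzuki–Miyaura coupling of an α‑bromo enone with an electron‑rich aryl boronate, the same bond construction as 3‑halochromone → isoflavone. Anhydrous fluoride activation spares the activated methyl ester and the tert‑butyl ester.

Step 6
Reactants: 9 methyl 5‑Ar‑3‑(benzyloxy)‑4‑oxo‑4H‑pyran‑2‑carboxylate
Product: 10 methyl 5‑Ar‑3‑hydroxy‑4‑oxo‑4H‑pyran‑2‑carboxylate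
Conditions: H2 (1 atm), 10% Pd/C, EtOAc, rt, stopped when 9 is consumed
Reagents that add atoms: none
Why: Hydrogenolysis of the benzyl ether of a 3‑oxy‑4‑pyranone, which is fast at one atmosphere; it is placed before the vinyl group exists, and the diaryl ether, both esters and the methyl ether are inert.

Step 7
Reactants: 10 methyl 5‑Ar‑3‑hydroxy‑4‑oxo‑4H‑pyran‑2‑carboxylate
Product: 11 methyl 5‑Ar‑4‑oxo‑3‑(trifluoromethanesulfonyloxy)‑4H‑pyran‑2‑carboxylate
Conditions: PhNTf2 (1.2 equiv), Et3N (2 equiv), DMAP (cat.), CH2Cl2, 0 °C → rt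
Reagents that add atoms: N‑phenylbis(trifluoromethanesulfonimide), O=S(=O)(N(c1ccccc1)S(=O)(=O)C(F)(F)F)C(F)(F)F
Why: O‑Sulfonylation of the acidic enol through its ammonium enolate; the imide reagent is chosen over triflic anhydride, which would also attack the pyranone carbonyl oxygen.

Step 8
Reactants: 11 methyl 5‑Ar‑4‑oxo‑3‑(trifluoromethanesulfonyloxy)‑4H‑pyran‑2‑carboxylate
Product: 12 methyl 5‑Ar‑3‑ethenyl‑4‑oxo‑4H‑pyran‑2‑carboxylate
Conditions: Bu3SnCH=CH2 (1.3 equiv), Pd(PPh3)4 (5 mol%), LiCl (3 equiv), 1,4‑dioxane, 90 °C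
Reagents that add atoms: tributyl(vinyl)stannane, C=C[Sn](CCCC)(CCCC)CCCC
Why: Stille coupling of an electron‑poor enol triflate, which adds readily to zerovalent palladium; the neutral conditions protect the base‑sensitive pyranone and the small vinyl group tolerates the two flanking substituents.

Step 9
Reactants: 12 methyl 5‑Ar‑3‑ethenyl‑4‑oxo‑4H‑pyran‑2‑carboxylate
Product: 13 5‑Ar‑3‑ethenyl‑4‑oxo‑4H‑pyran‑2‑carboxylic acid
Conditions: LiOH·H2O (1.2 equiv), THF/H2O (4:1), 0 °C; then 1 M HCl to pH 3, 0 °C
Reagents that add atoms: lithium hydroxide (hydroxide oxygen), [Li+].[OH-]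
Why: Saponification of a strongly activated pyranone‑2‑carboxylate, which proceeds at 0 °C with a small excess of hydroxide. The hindered tert‑butyl ester does not react, and the short cold exposure avoids hydroxide addition at C6.

Step 10
Reactants: 13 5‑Ar‑3‑ethenyl‑4‑oxo‑4H‑pyran‑2‑carboxylic acid
Product: 15 5‑Ar‑2‑(2‑diazoacetyl)‑3‑ethenyl‑4H‑pyran‑4‑one, via acid chloride 14 (not isolated)
Conditions: 1‑chloro‑N,N,2‑trimethylprop‑1‑en‑1‑amine (1.2 equiv), CH2Cl2, 0 °C → rt; then CH2N2 (3 equiv), Et2O/CH2Cl2, 0 °C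
Reagents that add atoms: diazomethane, C=[N+]=[N-]; 1‑chloro‑N,N,2‑trimethylprop‑1‑en‑1‑amine, CC(C)=C(Cl)N(C)C (chlorine of intermediate 14 only)
Why: The α‑chloroenamine makes the acid chloride without free HCl, so the tert‑butyl ester is safe. Acylation of diazomethane (first stage of an Arndt–Eistert sequence) then gives the diazoketone, with a second equivalent taking up the HCl.

Step 11
Reactants: 15 5‑Ar‑2‑(2‑diazoacetyl)‑3‑ethenyl‑4H‑pyran‑4‑one
Product: 18 tert‑butyl 2‑{4‑[5‑(7‑hydroxy‑4‑oxo‑4H‑chromen‑3‑yl)‑2‑methoxyphenoxy]phenyl}acetate, via dienylketene 16 (not isolated), via cyclohexadienone 17 (not isolated)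
Conditions: hν (365 nm LEDs, Pyrex), dry degassed ClCH2CH2Cl (0.005 M), 20 °C; then 60 °C, dark
Reagents that add atoms: none
Why: Excitation of the diazoketone expels N2 and pyranone carbon C2 shifts to the carbene carbon (Wolff rearrangement), giving ketene 16 attached through one CH to the future C8a. In 16 the ketene C=C, the ring double bond C8a=C4a and the vinyl group form a hexatriene whose central double bond is held cis by the pyranone, so thermal disrotatory six‑electron electrocyclisation closes the six‑membered ring A by forming C6–C7 and gives cyclohexa‑2,4‑dienone 17. Enolisation of 17 gives phenol 18 with the former ketene carbonyl as the 7‑hydroxyl, so no oxidant is needed, and no stereocentre is formed at any stage (C6 of 17 is a methylene). The closest known reaction type is the photochemical Wolff rearrangement of unsaturated diazoketones to dienylketenes that cyclise and tautomerise to phenols, the closing sequence of diazoketone‑based aromatic annulations. The step needs the 1,2‑shift to win over carbene addition to the neighbouring vinyl group and needs the ketene to meet no nucleophile. Direct irradiation without any metal favours the concerted shift from the s‑cis diazoketone, and high dilution in a dry aprotic solvent leaves ring closure as the only fast reaction of 16, also against acylation of the product phenol. Light of 365 nm is absorbed by the diazoketone but lies beyond the bands at which 4‑pyranones and the product chromone rearrange. The tert‑butyl ester, the diaryl ether and the methyl ether are inert to light of this wavelength and to a ketene.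

Step 12
Reactants: 18 tert‑butyl 2‑{4‑[5‑(7‑hydroxy‑4‑oxo‑4H‑chromen‑3‑yl)‑2‑methoxyphenoxy]phenyl}acetate
Product: 19 2‑{4‑[2‑hydroxy‑5‑(7‑hydroxy‑4‑oxo‑4H‑chromen‑3‑yl)phenoxy]phenyl}acetic acid
Conditions: BBr3 (8 equiv), CH2Cl2, −78 °C → rt; then H2O, 0 °C
Reagents that add atoms: none
Why: Lewis‑acid ether cleavage: bromide attacks the methyl group of the boron‑complexed anisole, and the tert‑butyl ester ionises under the same conditions. Diaryl ethers and chromones are stable to BBr3, so one operation frees the acid and the last protected phenol.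

Step 13
Reactants: 19 2‑{4‑[2‑hydroxy‑5‑(7‑hydroxy‑4‑oxo‑4H‑chromen‑3‑yl)phenoxy]phenyl}acetic acid; 20 2‑chlorobenzene‑1,3‑diol (1.5 equiv)
Product: 22 Bisoflavolin K, via deoxybenzoin 21 (not isolated)
Conditions: BF3·OEt2 (neat), 85 °C; then DMF, MeSO2Cl (3 equiv), 70 °C; aq. NaOAc work‑up
Reagents that add atoms: N,N‑dimethylformamide (carbon C2 of the new chromone), CN(C)C=O
Why: BF3‑promoted Friedel–Crafts acylation of 20 at C4, the only doubly activated position (para to one hydroxyl, ortho to the other), gives 21. The Vilsmeier‑type iminium from DMF and MeSO2Cl then formylates the boron‑complexed enol, and closure through the hydroxyl between chlorine and ketone with loss of dimethylamine places chlorine on C8. Free phenols on the arylacetic acid partner are tolerated in this one‑pot isoflavone synthesis, and the two activated positions of 20 outcompete the mono‑activated rings of 19.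

## Compound list

1 | tert‑butyl 2‑(4‑hydroxyphenyl)acetate | CC(C)(C)OC(=O)Cc1ccc(O)cc1 | starting material
2 | (5‑bromo‑2‑methoxyphenyl)boronic acid | COc1ccc(Br)cc1B(O)O | starting material
3 | tert‑butyl 2‑[4‑(5‑bromo‑2‑methoxyphenoxy)phenyl]acetate | COc1ccc(Br)cc1Oc1ccc(CC(=O)OC(C)(C)C)cc1 | intermediate
4 | tert‑butyl 2‑{4‑[2‑methoxy‑5‑(4,4,5,5‑tetramethyl‑1,3,2‑dioxaborolan‑2‑yl)phenoxy]phenyl}acetate | COc1ccc(B2OC(C)(C)C(C)(C)O2)cc1Oc1ccc(CC(=O)OC(C)(C)C)cc1 | intermediate
5 | 3‑(benzyloxy)‑4‑oxo‑4H‑pyran‑2‑carboxylic acid | O=C(O)c1occc(=O)c1OCc1ccccc1 | starting material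
6 | methyl 3‑(benzyloxy)‑4‑oxo‑4H‑pyran‑2‑carboxylate | COC(=O)c1occc(=O)c1OCc1ccccc1 | intermediate
7 | methyl 3‑(benzyloxy)‑5,6‑dibromo‑4‑oxo‑5,6‑dihydro‑4H‑pyran‑2‑carboxylate (trans, racemic, one enantiomer drawn; not isolated) | COC(=O)C1=C(OCc2ccccc2)C(=O)[C@H](Br)[C@@H](Br)O1 | intermediate
8 | methyl 3‑(benzyloxy)‑5‑bromo‑4‑oxo‑4H‑pyran‑2‑carboxylate | COC(=O)c1occ(Br)c(=O)c1OCc1ccccc1 | intermediate
9 | methyl 3‑(benzyloxy)‑5‑{3‑[4‑(2‑tert‑butoxy‑2‑oxoethyl)phenoxy]‑4‑methoxyphenyl}‑4‑oxo‑4H‑pyran‑2‑carboxylate | COC(=O)c1occ(-c2ccc(OC)c(Oc3ccc(CC(=O)OC(C)(C)C)cc3)c2)c(=O)c1OCc1ccccc1 | intermediate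
10 | methyl 5‑{3‑[4‑(2‑tert‑butoxy‑2‑oxoethyl)phenoxy]‑4‑methoxyphenyl}‑3‑hydroxy‑4‑oxo‑4H‑pyran‑2‑carboxylate | COC(=O)c1occ(-c2ccc(OC)c(Oc3ccc(CC(=O)OC(C)(C)C)cc3)c2)c(=O)c1O | intermediate
11 | methyl 5‑{3‑[4‑(2‑tert‑butoxy‑2‑oxoethyl)phenoxy]‑4‑methoxyphenyl}‑4‑oxo‑3‑(trifluoromethanesulfonyloxy)‑4H‑pyran‑2‑carboxylate | COC(=O)c1occ(-c2ccc(OC)c(Oc3ccc(CC(=O)OC(C)(C)C)cc3)c2)c(=O)c1OS(=O)(=O)C(F)(F)F | intermediate
12 | methyl 5‑{3‑[4‑(2‑tert‑butoxy‑2‑oxoethyl)phenoxy]‑4‑methoxyphenyl}‑3‑ethenyl‑4‑oxo‑4H‑pyran‑2‑carboxylate | COC(=O)c1occ(-c2ccc(OC)c(Oc3ccc(CC(=O)OC(C)(C)C)cc3)c2)c(=O)c1C=C | intermediate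
13 | 5‑{3‑[4‑(2‑tert‑butoxy‑2‑oxoethyl)phenoxy]‑4‑methoxyphenyl}‑3‑ethenyl‑4‑oxo‑4H‑pyran‑2‑carboxylic acid | O=C(O)c1occ(-c2ccc(OC)c(Oc3ccc(CC(=O)OC(C)(C)C)cc3)c2)c(=O)c1C=C | intermediate
14 | 5‑{3‑[4‑(2‑tert‑butoxy‑2‑oxoethyl)phenoxy]‑4‑methoxyphenyl}‑3‑ethenyl‑4‑oxo‑4H‑pyran‑2‑carbonyl chloride (not isolated) | O=C(Cl)c1occ(-c2ccc(OC)c(Oc3ccc(CC(=O)OC(C)(C)C)cc3)c2)c(=O)c1C=C | intermediate
15 | 5‑{3‑[4‑(2‑tert‑butoxy‑2‑oxoethyl)phenoxy]‑4‑methoxyphenyl}‑2‑(2‑diazoacetyl)‑3‑ethenyl‑4H‑pyran‑4‑one | [N-]=[N+]=CC(=O)c1occ(-c2ccc(OC)c(Oc3ccc(CC(=O)OC(C)(C)C)cc3)c2)c(=O)c1C=C | intermediate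
16 | 5‑{3‑[4‑(2‑tert‑butoxy‑2‑oxoethyl)phenoxy]‑4‑methoxyphenyl}‑3‑ethenyl‑2‑(2‑oxoethenyl)‑4H‑pyran‑4‑one (dienylketene; not isolated) | O=C=Cc1occ(-c2ccc(OC)c(Oc3ccc(CC(=O)OC(C)(C)C)cc3)c2)c(=O)c1C=C | intermediate
17 | tert‑butyl 2‑{4‑[5‑(4,7‑dioxo‑6,7‑dihydro‑4H‑chromen‑3‑yl)‑2‑methoxyphenoxy]phenyl}acetate (not isolated) | O=C1CC=C2C(=O)C(-c3ccc(OC)c(Oc4ccc(CC(=O)OC(C)(C)C)cc4)c3)=COC2=C1 | intermediate
18 | tert‑butyl 2‑{4‑[5‑(7‑hydroxy‑4‑oxo‑4H‑chromen‑3‑yl)‑2‑methoxyphenoxy]phenyl}acetate | O=c1c(-c2ccc(OC)c(Oc3ccc(CC(=O)OC(C)(C)C)cc3)c2)coc2cc(O)ccc12 | intermediate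
19 | 2‑{4‑[2‑hydroxy‑5‑(7‑hydroxy‑4‑oxo‑4H‑chromen‑3‑yl)phenoxy]phenyl}acetic acid | O=c1c(-c2ccc(O)c(Oc3ccc(CC(=O)O)cc3)c2)coc2cc(O)ccc12 | intermediate
20 | 2‑chlorobenzene‑1,3‑diol (2‑chlororesorcinol) | Oc1cccc(O)c1Cl | starting material
21 | 3‑(3‑{4‑[2‑(3‑chloro‑2,4‑dihydroxyphenyl)‑2‑oxoethyl]phenoxy}‑4‑hydroxyphenyl)‑7‑hydroxy‑4H‑chromen‑4‑one (not isolated) | O=C(Cc1ccc(Oc2cc(-c3coc4cc(O)ccc4c3=O)ccc2O)cc1)c1ccc(O)c(Cl)c1O | intermediate
22 | Bisoflavolin K, 8‑chloro‑7‑hydroxy‑3‑{4‑[2‑hydroxy‑5‑(7‑hydroxy‑4‑oxo‑4H‑chromen‑3‑yl)phenoxy]phenyl}‑4H‑chromen‑4‑one | O=c1c(-c2ccc(O)c(Oc3ccc(-c4coc5c(Cl)c(O)ccc5c4=O)cc3)c2)coc2cc(O)ccc12 | target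

## Step count and least certain steps

Total: 13 steps. Longest linear sequence: 11 steps (from 5 through steps 3–13, or from 1 and 2 through steps 1, 2 and 5–13).

**Risk at step 11 (key step).** The ketene may be intercepted by adventitious water or by the phenol of the product before it closes. The carbene may add to the neighbouring vinyl group instead of rearranging, or the pyranone and product chromophores may undergo secondary photochemistry. Fallback: the chlorine‑free isoflavone is made without annulating ring A. Commercial 2'‑hydroxy‑4'‑methoxyacetophenone F1 is condensed with N,N‑dimethylformamide dimethyl acetal to (E)‑enaminone F2, which iodine cyclises to 3‑iodo‑7‑methoxychromone F3. Suzuki coupling of F3 with boronate 4 (Pd(dppf)Cl2, CsF, dioxane) gives 7‑methoxyisoflavone F4. BBr3 then removes both methyl ethers and the tert‑butyl ester. The fallback sets out from 4 and returns to the route at 19.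

**Risk at step 10.** Diazomethane may undergo dipolar cycloaddition to the electron‑poor vinyl group or to a pyranone double bond, and traces of HCl may cause partial loss of the tert‑butyl ester. Fallback: no diazoalkane is used. Acid chloride 14, made from 13 as in step 10, is coupled with SnMe4 (benzylchlorobis(triphenylphosphine)palladium as catalyst) to methyl ketone F5. Its lithium enolate (LiN(SiMe3)2, one equivalent, −78 °C; the acetyl group is more acidic than the arylacetate) is acylated with 2,2,2‑trifluoroethyl trifluoroacetate to trifluoroacetyl diketone F6. Detrifluoroacetylative diazo transfer from methanesulfonyl azide (Et3N, H2O, MeCN) then gives the diazoketone. The fallback sets out from 14 and returns at 15.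

**Risk at step 13.** The acid may acylate or esterify the phenol rings of its own kind (oligomerisation), the iminium reagent may C‑formylate an electron‑rich ring, and closure of the deoxybenzoin may stay incomplete. Fallback: the phenol is kept masked and the deoxybenzoin is isolated. From 18, CF3CO2H in CH2Cl2 cleaves only the tert‑butyl ester to methoxy acid F7. BF3·OEt2 with 20 gives deoxybenzoin F8, which is purified and closed with N,N‑dimethylformamide dimethyl acetal (THF, 65 °C) to monomethyl ether F9. BBr3 then cleaves the methyl ether. The fallback sets out from 18 and returns at 22.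

**Risk at step 6.** Over‑hydrogenation may saturate the aryl‑substituted C5=C6 bond, or the hydrogenolysis may stall through binding of the chelating 3‑hydroxy‑4‑pyranone to the catalyst. Fallback: the benzyl group is removed before the aryl group is attached and without hydrogen. From 8, BCl3 (CH2Cl2, −78 → 0 °C) gives methyl 5‑bromo‑3‑hydroxy‑4‑oxo‑4H‑pyran‑2‑carboxylate F10, and Suzuki coupling of F10 with boronate 4 (Pd(dppf)Cl2, CsF in excess, dioxane) forms the aryl–C5 bond on the free enol. The fallback sets out from 8 and returns at 10.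

## Further compounds

F1 | step 11 | 2'‑hydroxy‑4'‑methoxyacetophenone (purchased) | CC(=O)c1ccc(OC)cc1O
F2 | step 11 | (E)‑3‑(dimethylamino)‑1‑(2‑hydroxy‑4‑methoxyphenyl)prop‑2‑en‑1‑one | CN(C)/C=C/C(=O)c1ccc(OC)cc1O
F3 | step 11 | 3‑iodo‑7‑methoxy‑4H‑chromen‑4‑one | O=c1c(I)coc2cc(OC)ccc12
F4 | step 11 | tert‑butyl 2‑{4‑[2‑methoxy‑5‑(7‑methoxy‑4‑oxo‑4H‑chromen‑3‑yl)phenoxy]phenyl}acetate | O=c1c(-c2ccc(OC)c(Oc3ccc(CC(=O)OC(C)(C)C)cc3)c2)coc2cc(OC)ccc12
F5 | step 10 | 2‑acetyl‑5‑{3‑[4‑(2‑tert‑butoxy‑2‑oxoethyl)phenoxy]‑4‑methoxyphenyl}‑3‑ethenyl‑4H‑pyran‑4‑one | CC(=O)c1occ(-c2ccc(OC)c(Oc3ccc(CC(=O)OC(C)(C)C)cc3)c2)c(=O)c1C=C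
F6 | step 10 | 5‑{3‑[4‑(2‑tert‑butoxy‑2‑oxoethyl)phenoxy]‑4‑methoxyphenyl}‑3‑ethenyl‑2‑(4,4,4‑trifluoro‑3‑oxobutanoyl)‑4H‑pyran‑4‑one | O=C(CC(=O)C(F)(F)F)c1occ(-c2ccc(OC)c(Oc3ccc(CC(=O)OC(C)(C)C)cc3)c2)c(=O)c1C=C
F7 | step 13 | 2‑{4‑[5‑(7‑hydroxy‑4‑oxo‑4H‑chromen‑3‑yl)‑2‑methoxyphenoxy]phenyl}acetic acid | O=c1c(-c2ccc(OC)c(Oc3ccc(CC(=O)O)cc3)c2)coc2cc(O)ccc12
F8 | step 13 | 3‑(3‑{4‑[2‑(3‑chloro‑2,4‑dihydroxyphenyl)‑2‑oxoethyl]phenoxy}‑4‑methoxyphenyl)‑7‑hydroxy‑4H‑chromen‑4‑one | O=C(Cc1ccc(Oc2cc(-c3coc4cc(O)ccc4c3=O)ccc2OC)cc1)c1ccc(O)c(Cl)c1O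
F9 | step 13 | 8‑chloro‑7‑hydroxy‑3‑{4‑[5‑(7‑hydroxy‑4‑oxo‑4H‑chromen‑3‑yl)‑2‑methoxyphenoxy]phenyl}‑4H‑chromen‑4‑one | O=c1c(-c2ccc(OC)c(Oc3ccc(-c4coc5c(Cl)c(O)ccc5c4=O)cc3)c2)coc2cc(O)ccc12
F10 | step 6 | methyl 5‑bromo‑3‑hydroxy‑4‑oxo‑4H‑pyran‑2‑carboxylate | COC(=O)c1occ(Br)c(=O)c1O
A1 | alternative 1 | 8‑chloro‑7‑hydroxy‑3‑{4‑[2‑methoxy‑5‑(7‑methoxy‑4‑oxo‑4H‑chromen‑3‑yl)phenoxy]phenyl}‑4H‑chromen‑4‑one | O=c1c(-c2ccc(OC)c(Oc3ccc(-c4coc5c(Cl)c(O)ccc5c4=O)cc3)c2)coc2cc(OC)ccc12
A2 | alternative 1 | 3‑{4‑[2‑methoxy‑5‑(7‑methoxy‑4‑oxo‑4H‑chromen‑3‑yl)phenoxy]phenyl}‑5‑(4‑methylbenzenesulfinyl)‑4H‑pyran‑4‑one (racemic at sulfur) | O=c1c(-c2ccc(Oc3cc(-c4coc5cc(OC)ccc5c4=O)ccc3OC)cc2)cocc1S(=O)c1ccc(C)cc1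
A3 | alternative 1 | (1Z,3E)‑1‑chloro‑4‑methoxy‑2‑(trimethylsilyloxy)buta‑1,3‑diene | CO/C=C/C(O[Si](C)(C)C)=C/Cl
A4 | alternative 2 | 3‑{3‑[4‑(8‑chloro‑7‑methoxy‑4‑oxo‑4H‑chromen‑3‑yl)phenoxy]‑4‑methoxyphenyl}‑3‑hydroxy‑7‑methoxychroman‑4‑one (racemic, R enantiomer drawn) | COc1ccc2c(c1)OC[C@](O)(c1ccc(OC)c(Oc3ccc(-c4coc5c(Cl)c(OC)ccc5c4=O)cc3)c1)C2=O
A5 | alternative 2 | 2‑(2‑{3‑[4‑(8‑chloro‑7‑methoxy‑4‑oxo‑4H‑chromen‑3‑yl)phenoxy]‑4‑methoxyphenyl}‑2‑oxoethoxy)‑4‑methoxybenzaldehyde | COc1ccc(C=O)c(OCC(=O)c2ccc(OC)c(Oc3ccc(-c4coc5c(Cl)c(OC)ccc5c4=O)cc3)c2)c1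
A6 | alternative 3 | tert‑butyl 2‑{4‑[2‑methoxy‑5‑(7‑methoxy‑4‑oxo‑4H‑chromen‑3‑yl)phenoxy]phenyl}acetate | O=c1c(-c2ccc(OC)c(Oc3ccc(CC(=O)OC(C)(C)C)cc3)c2)coc2cc(OC)ccc12
A7 | alternative 3 | 2‑[2‑{3‑[4‑(2‑tert‑butoxy‑2‑oxoethyl)phenoxy]‑4‑methoxyphenyl}‑2‑(triphenylphosphoranylidene)acetyl]‑5‑methoxyphenyl formate | O=COc1cc(OC)ccc1C(=O)C(=P(c1ccccc1)(c1ccccc1)c1ccccc1)c1ccc(OC)c(Oc2ccc(CC(=O)OC(C)(C)C)cc2)c1
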